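Its constants are made up; the rest is arithmetic.

Lowering the temperature does two things to this pair of conformers: it moves their equilibrium and it slows their exchange, and here these two pull the share of target in opposite directions. These flasks start with starting material and free catalyst, and no other conformer is charged.

| flask | starting material | free catalyst | temperature | time |
|---|---|---|---|---|
| north-west | 0.30 M | 3.9 mol% | 55 °C | 1.0 min |
| north | 0.30 M | 3.9 mol% | −5 °C | 1.0 min |
| north-east | 0.30 M | 3.9 mol% | −35 °C | 1.0 min |
| south-west | 0.30 M | 3.9 mol% | 25 °C | 1.0 min |

    starting material + free catalyst → free catalyst + target (k1 = 5.4 L mol⁻¹ s⁻¹, Ea1 = 56.0 kJ mol⁻¹)
    free catalyst + other conformer → free catalyst + isomer of the product (k2 = 13 L mol⁻¹ s⁻¹, Ea2 = 56.0 kJ mol⁻¹)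
    free catalyst + target → spent catalyst (k3 = 0.022 L mol⁻¹ s⁻¹, Ea3 = 56.0 kJ mol⁻¹)
    starting material ⇌ other conformer (K4 = 0.86, k4 = 2.5 s⁻¹, Ea4 = 65.0 kJ mol⁻¹, ΔH4 = −9.00 kJ mol⁻¹)
    (constants at 25 °C)

- constants are those at 25 °C; use the activation energies and enthalpies for any other temperature
- in a conversion other conformer counts as not yet reacted
- the share counts what is present at the end, not what went on to other products

1. the flask that comes out highest in share of target in all that became target or isomer of the product, or "all alike" when all lie within 1.5 percentage points (north-west / north / north-east / south-west / all alike)
2. share of target in all that became target or isomer of the product, north-west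
3. share of target in all that became target or isomer of the product, north
4. share of target in all that became target or isomer of the product, north-east
5. share of target in all that became target or isomer of the product, south-west

Target forms from starting material and isomer of the product from other conformer, both on the same free catalyst. At any moment, therefore, target's share of what is forming is k(target)·c(starting material) divided by that same term plus k(isomer)·c(other conformer). Because both products form with the same activation energy, 56.0 kJ mol⁻¹, the ratio k(isomer)/k(target) stays 2.41 at each of these temperatures.

We ask first what the end state of the exchange must be. There c(other conformer)/c(starting material) equals K, and the share becomes k(target)/(k(target) + k(isomer)·K). We call this the exchange share, the Curtin–Hammett limit. In the north flask K is 1.29, so the exchange share is 24.3 %. It is 40.2 % in north-west, 32.6 % in south-west and 16.2 % in north-east.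

So north-east has the lowest exchange share, and yet we expect it to give the highest share of target. The second question, how fast that end state is approached, clears this up. In north the exchange has a relaxation half-life of 2.94 s, far shorter than the run, so we expect north near its exchange share, and somewhat above it, since the flask starts without other conformer. In north-east the forward constant falls to 0.00338 s⁻¹ and the half-life rises to 2.33 min, longer than the run. We therefore take other conformer in north-east as growing roughly linearly from nothing, and averaging over the run gives our own figure for north-east, 80.4 %, above the exchange shares of the other flasks.

The forecast gives 39.2 % north-west, 28.7 % north, 80.5 % north-east and 33.5 % south-west, with north-east highest, reasoning: “At −35 °C the conformers barely interconvert within the minute”.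

The flasks give 39.2 % north-west, 28.7 % north, 80.5 % north-east and 33.4 % south-west, so north-east stands highest, at a conversion of 1.43 %. North stands 4.4 percentage points above its exchange share 24.3 % at a conversion of 40.7 %, which amounts to an excess of 1.77 % of the charge as target.

The neighbour is the north flask read at 25 s, still well past the relaxation, with the same exchange share. Assuming the same excess on the 18.8 % of target and isomer of the product there gives 33.8 %, and that flask reads 33.1 %.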